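Slowness of feed was the thing to price: what reagent dosed over 24.0 min bought, set against the same reagent present from the first minute.

    reagent + open intermediate → side product (k1 = 0.00345 M⁻¹ s⁻¹)
    substrate + reagent ⇌ open intermediate (K2 = 9.9 M⁻¹, k2 = 0.0100 M⁻¹ s⁻¹)
    substrate + reagent → target (k3 = 0.00184 M⁻¹ s⁻¹)
    capture agent + open intermediate → trapped intermediate (k4 = 0.00204 M⁻¹ s⁻¹)

common to all: substrate 0.050 M; capture agent 0.0150 M
- red: reagent 0.0550 M; time 30 min; plug flow through a tube for 30 min, no back-mixing
- amber: reagent 0.0550 M; a single well-mixed tank run continuously and read at steady state, 30 min in it on average
- ochre: reagent 0.0550 M (fed, over 24.0 min); time 30 min; a stirred flask in which reagent is dosed at a steady rate over 24.0 min without added volume, worked up at 30 min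
- grey: reagent 0.0550 M; time 30 min; a closed flask charged with all of it at once and left for 30 min

* the set-up with the highest share of target in all that became target or side product or trapped intermediate, at the outlet or at the end ("none" if the first two lie within 2 percentage points) (red / amber / ochre / grey / none)
* share of target in all that became target or side product or trapped intermediate, at the outlet or at the end, red
* share of target in all that became target or side product or trapped intermediate, at the outlet or at the end, amber
* share of target in all that became target or side product or trapped intermediate, at the outlet or at the end, ochre
* share of target in all that became target or side product or trapped intermediate, at the outlet or at the end, grey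

- the stated concentrations are those of everything mixed, before any reaction; amounts are the same in each set-up
- the feed brings no volume worth counting
- run time (red): 30 min

I began with the scheme. Target and side product each consume reagent, so [reagent] cancels from their ratio: side product per target (the selectivity factor here) went as 0.00345 [open intermediate] over 0.00184 [substrate]. Trapped intermediate also draws on the open intermediate, so I counted side product plus trapped intermediate as one loss per target, and the share asked for is one over one plus that loss.

I solved the two ends. Early on, [open intermediate]/[substrate] grew with 0.0100 M⁻¹ s⁻¹ times the time integral of [reagent], which I called exposure, and the loss grew roughly with it. Late on, with the drains on the open intermediate neglected, that ratio tends to 9.9 M⁻¹ times [reagent], however the reagent arrived. At full [reagent], I reckoned that the two ends join over a time of about 10.7 min.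

Then the vessels. The red tube and the grey flask have the same history, so I expected equal shares, and I left the amber tank unreckoned. In ochre, with consumption ignored, exposure at the end was that of 18.0 min of full charge, not 30 min. That gave the dosing ratio, one minus the dosing time over twice the run time, 0.600. The joining time of 10.7 min was shorter than the 30 min run, so I did not expect the early end to hold throughout. My estimate for ochre's loss per target therefore lay between red's loss multiplied by this ratio and red's loss itself, with ochre ahead.

The forecast named ochre, with 66.8 % for red, 66.1 % for amber, 73.6 % for ochre and 66.8 % for grey, holding that “slow dosing wins by keeping reagent and intermediate low early on”.

The simulation gave 67.0 % for red, 66.2 % for amber, 73.8 % for ochre and 67.0 % for grey, so loss per target was 0.492 in red and 0.354 in ochre, a ratio of 0.720, above the dosing ratio of 0.600 and below one. For 300 min the same formula gave 0.960, and at that time the shares stood at 64.2 % in red and 64.4 % in ochre.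

Its constants belong to no real substance; the result is computed.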